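Ring A is disconnected at C1–C2 (labdane numbering), the one ring bond whose two carbons are plain methylenes, set between the quaternary C10 and C3. Ring-closing metathesis forms it from a cyclohexanone (ring B) that carries a vinyl group on C10 and, trans to it on C5, a pent-4-enoate arm (C4, C3, C2, C19). In one operation the trans-decalin is closed; its rigid chair then directs hydrogen to C9 and methyl iodide to the α face of C4. The ring B stereocentres come from a CBS reduction relayed by an Ireland–Claisen rearrangement (C5) and an anti cuprate addition (C10); C13 comes from methyl hydrogen (R)-3-methylglutarate.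

Key step: step 11

Remark on numbering: ring A = C1–C5 and C10; ring B = C5–C10; C17 = methylene carbon on C8; C18 (methyl) and C19 (carboxyl) on C4; C20 = methyl on C10; side chain C11–C15 on C9 with C16 on C13.
Remark on assumptions: 10 is taken as a purchasable enantiopure building block; compounds 6–9 and 14–20 are carried as C4 epimer mixtures (C4 undefined in their SMILES), which converge in step 14.

Step 1
Reactants: 1 2-methylcyclohex-2-en-1-one
Product: 2 (1S)-2-methylcyclohex-2-en-1-ol
Conditions: (R)-1-methyl-3,3-diphenyltetrahydro-1H,3H-pyrrolo[1,2-c][1,3,2]oxazaborole ((R)-Me-CBS, 10 mol%), BH3·SMe2, THF, −20 °C; aq. NH4Cl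
Reagents that add atoms: none
Why: Corey–Bakshi–Shibata reduction, in which the α-methylvinyl side of the ketone acts as the large group, so that the (R)-oxazaborolidine–borane complex should deliver hydride to the face that gives the (S)-allylic alcohol by 1,2-reduction.

Step 2
Reactants: 2 (1S)-2-methylcyclohex-2-en-1-ol; 3 pent-4-enoic acid
Product: 4 (1S)-2-methylcyclohex-2-en-1-yl pent-4-enoate
Conditions: DCC, 4-(dimethylamino)pyridine (cat.), CH2Cl2, 0 °C → rt
Reagents that add atoms: none
Why: Steglich esterification acylates the allylic alcohol at oxygen and leaves the carbinol stereocentre untouched.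

Step 3
Reactants: 4 (1S)-2-methylcyclohex-2-en-1-yl pent-4-enoate
Product: 7 2-[(1S)-2-methylcyclohex-2-en-1-yl]pent-4-enoic acid, via ketene silyl acetal 5 (not isolated), via trimethylsilyl ester 6 (not isolated)
Conditions: LiN(iPr)2, THF, −78 °C; Me3SiCl, −78 → 60 °C; then 1 M HCl
Reagents that add atoms: none
Why: Ireland–Claisen rearrangement, whose suprafacial [3,3] shift forms the C4–C5 bond on the ring face that the C9–O bond leaves, so that the carbinol chirality is transferred to C5 and the alkene moves to C9=C10, while C4 forms as an epimer mixture that step 14 later resets.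

Step 4
Reactants: 7 2-[(1S)-2-methylcyclohex-2-en-1-yl]pent-4-enoic acid
Product: 8 2-(trimethylsilyl)ethyl 2-[(1S)-2-methylcyclohex-2-en-1-yl]pent-4-enoate
Conditions: Me3SiCH2CH2OH, DCC, 4-(dimethylamino)pyridine (cat.), CH2Cl2, rt
Reagents that add atoms: 2-(trimethylsilyl)ethanol, C[Si](C)(C)CCO
Why: Steglich esterification masks the acid as a fluoride-labile ester that should survive the organometallic, metathesis, hydrogenation, ylide and amide-base steps.

Step 5
Reactants: 8 2-(trimethylsilyl)ethyl 2-[(1S)-2-methylcyclohex-2-en-1-yl]pent-4-enoate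
Product: 9 2-(trimethylsilyl)ethyl 2-[(1S)-2-methyl-4-oxocyclohex-2-en-1-yl]pent-4-enoate
Conditions: dirhodium tetrakis(caprolactamate), Rh2(C6H10NO)4 (1 mol%), tBuOOH (70% aq.), K2CO3, CH2Cl2, rt
Reagents that add atoms: tert-butyl hydroperoxide, CC(C)(C)OO
Why: radical allylic oxidation in which the tert-butylperoxyl radical abstracts hydrogen from the ring methylene C8 next to the trisubstituted alkene (more activated than C3–H, less hindered than C5–H) and the mixed peroxide collapses to the β-methyl enone without touching C5.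

Step 6
Reactants: 10 (3R)-5-methoxy-3-methyl-5-oxopentanoic acid
Product: 11 methyl (3R)-5-hydroxy-3-methylpentanoate
Conditions: BH3·SMe2, THF, 0 °C → rt
Reagents that add atoms: none
Why: chemoselective borane reduction of the carboxylic acid through its acyloxyborane in the presence of the methyl ester, with the stereocentre untouched.

Step 7
Reactants: 11 methyl (3R)-5-hydroxy-3-methylpentanoate
Product: 12 methyl (3R)-5-[(tert-butyldimethylsilyl)oxy]-3-methylpentanoate
Conditions: tBuMe2SiCl, imidazole, DMF, 0 °C → rt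
Reagents that add atoms: tert-butyldimethylsilyl chloride, CC(C)(C)[Si](C)(C)Cl
Why: standard silylation of the primary alcohol, done at once so that the hydroxy ester cannot lactonise.

Step 8
Reactants: 12 methyl (3R)-5-[(tert-butyldimethylsilyl)oxy]-3-methylpentanoate
Product: 13 (3R)-5-[(tert-butyldimethylsilyl)oxy]-3-methylpentanal
Conditions: iBu2AlH (1.1 equiv), CH2Cl2, −78 °C; aq. KNaC4H4O6
Reagents that add atoms: none
Why: partial ester reduction, which stops at the aluminium hemiacetal at −78 °C and releases the aldehyde on work-up; the β-stereocentre cannot epimerise.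

Step 9
Reactants: 9 2-(trimethylsilyl)ethyl 2-[(1S)-2-methyl-4-oxocyclohex-2-en-1-yl]pent-4-enoate; 13 (3R)-5-[(tert-butyldimethylsilyl)oxy]-3-methylpentanal
Product: 15 2-(trimethylsilyl)ethyl 2-[(1S,2S)-2-ethenyl-3-[(3R)-5-(tert-butyldimethylsilyloxy)-1-hydroxy-3-methylpentyl]-2-methyl-4-oxocyclohexyl]pent-4-enoate, via bromomagnesium enolate 14 (not isolated)
Conditions: CH2=CHMgBr (1.3 equiv), CuBr·SMe2 (20 mol%), THF, −78 → −30 °C; then 13, −78 °C; aq. NH4Cl
Reagents that add atoms: vinylmagnesium bromide, C=C[Mg]Br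
Why: copper-catalysed conjugate addition with aldol trapping of the regiodefined enolate, in which the vinyl group should enter C10 anti to the C5 arm (vinyl trans, methyl cis to it), while the C9 and C11 centres form as mixtures that steps 10 and 12 erase.

Step 10
Reactants: 15 the aldol from step 9
Product: 17 2-(trimethylsilyl)ethyl 2-[(1S,2S)-2-ethenyl-3-[(3S)-5-(tert-butyldimethylsilyloxy)-3-methylpentylidene]-2-methyl-4-oxocyclohexyl]pent-4-enoate, via mesylate 16 (not isolated)
Conditions: MeSO2Cl, Et3N, CH2Cl2, 0 °C; then DBU, rt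
Reagents that add atoms: none
Why: mesylation and E1cB elimination (aldol dehydration) through the acidic C9–H should give the exocyclic enone as an E/Z mixture in which all aldol diastereomers converge.

Step 11
Reactants: 17 the dienone from step 10
Product: 18 2-(trimethylsilyl)ethyl (4aS,8aS)-5-[(3S)-5-(tert-butyldimethylsilyloxy)-3-methylpentylidene]-4a-methyl-6-oxo-1,2,4a,5,6,7,8,8a-octahydronaphthalene-1-carboxylate
Conditions: second-generation Hoveyda–Grubbs catalyst, (H2IMes)Cl2Ru=CH(C6H4-2-OiPr) (5 mol%), toluene (0.005 M), 80 °C, argon sparge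
Reagents that add atoms: none
Why: Ring-closing olefin metathesis: the ruthenium alkylidene loads at the unhindered allyl terminus (C2), adds across the C10 vinyl group in a [2+2] step, and the ruthenacyclobutane cycloreverts to the C1=C2 alkene and ethylene. The closest known reaction type is the ring-closing metathesis of 1,7-dienes onto a vinyl group at a quaternary carbon to give cyclohexenes. Ring A closes as a six-membered carbocycle fused trans to ring B, because the vinyl group and the C4 arm lie trans-diequatorial on the ring B chair and are gauche across C5–C10. No stereocentre is created; C5 and C10 are already fixed, and both C4 epimers cyclise. The step needs chemoselectivity for the two terminal alkenes over the C9=C11 enone alkene, which the substrate secures because that alkene is trisubstituted and electron-poor and because closing onto it would put a bridgehead alkene into a bicyclo[3.3.1]nonane. High dilution and removal of ethylene hold back cross-metathesis of the allyl terminus.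

Step 12
Reactants: 18 the octalinone from step 11
Product: 19 2-(trimethylsilyl)ethyl (4aS,5R,8aS)-5-[(3S)-5-(tert-butyldimethylsilyloxy)-3-methylpentyl]-4a-methyl-6-oxodecahydronaphthalene-1-carboxylate
Conditions: H2 (3 atm), 10% Pd/C, EtOAc, rt
Reagents that add atoms: none
Why: heterogeneous hydrogenation saturates C1=C2 and the enone C9=C11 bond, and hydrogen should reach C9 from the α face opposite the axial C10 methyl, giving the equatorial side chain that base equilibration through the C8 enolate also favours.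

Step 13
Reactants: 19 the decalone from step 12
Product: 20 2-(trimethylsilyl)ethyl (4aS,5S,8aS)-5-[(3S)-5-(tert-butyldimethylsilyloxy)-3-methylpentyl]-4a-methyl-6-methylidenedecahydronaphthalene-1-carboxylate
Conditions: Ph3PCH3Br, KN(SiMe3)2, THF/toluene, 0 → 70 °C
Reagents that add atoms: methyltriphenylphosphonium bromide, C[P+](c1ccccc1)(c1ccccc1)c1ccccc1.[Br-]
Why: Wittig methylenation of the hindered C8 ketone with excess ylide, under which any 9-epimer should equilibrate to the equatorial one before olefination fixes it.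

Step 14
Reactants: 20 the exocyclic alkene from step 13
Product: 22 2-(trimethylsilyl)ethyl (1S,4aR,5S,8aR)-5-[(3S)-5-(tert-butyldimethylsilyloxy)-3-methylpentyl]-1,4a-dimethyl-6-methylidenedecahydronaphthalene-1-carboxylate, via lithium ester enolate 21 (not isolated)
Conditions: LiN(iPr)2 (2 equiv), THF, −78 → 0 °C; then MeI, DMPU, −78 °C → rt
Reagents that add atoms: iodomethane, CI
Why: ester enolate alkylation in which both C4 epimers give one exocyclic enolate that methyl iodide should attack from the equatorial α face, the β face being screened by the 1,3-diaxial C10 methyl, so that the ester ends up axial (C19) and C4 is S.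

Step 15
Reactants: 22 the methylated ester from step 14
Product: 23 (1S,4aR,5S,8aR)-5-[(3S)-5-hydroxy-3-methylpentyl]-1,4a-dimethyl-6-methylidenedecahydronaphthalene-1-carboxylic acid
Conditions: Bu4NF (4 equiv), THF, rt → 45 °C; 1 M HCl work-up at 0 °C
Reagents that add atoms: none
Why: fluoride-induced desilylation cleaves the silyl ether and, by attack at silicon and β-fragmentation with loss of ethylene, the hindered 2-(trimethylsilyl)ethyl ester without any attack at the shielded carbonyl.

Step 16
Reactants: 23 the hydroxy acid from step 15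
Product: 24 (1S,4aR,5S,8aR)-5-[(3S)-5-acetoxy-3-methylpentyl]-1,4a-dimethyl-6-methylidenedecahydronaphthalene-1-carboxylic acid
Conditions: Ac2O, pyridine, 4-(dimethylamino)pyridine (cat.), CH2Cl2, 0 °C → rt; aq. NaHCO3, then dilute acid
Reagents that add atoms: acetic anhydride, CC(=O)OC(C)=O
Why: O-acetylation of the primary alcohol, in which the neopentylic acid at most forms a mixed anhydride that the aqueous work-up hydrolyses back.

Compound list

1 | 2-methylcyclohex-2-en-1-one | CC1=CCCCC1=O | starting material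
2 | (1S)-2-methylcyclohex-2-en-1-ol | O[C@H]1CCCC=C1C | intermediate
3 | pent-4-enoic acid | C=CCCC(=O)O | starting material
4 | (1S)-2-methylcyclohex-2-en-1-yl pent-4-enoate | C=CCCC(=O)O[C@H]1CCCC=C1C | intermediate
5 | ketene silyl acetal of 4, 1-[(1S)-2-methylcyclohex-2-en-1-yl]oxy-1-(trimethylsilyloxy)penta-1,4-diene (enol ether geometry undefined) | C=CCC=C(O[Si](C)(C)C)O[C@H]1CCCC=C1C | intermediate (not isolated)
6 | trimethylsilyl 2-[(1S)-2-methylcyclohex-2-en-1-yl]pent-4-enoate (C4 epimers) | C=CCC(C(=O)O[Si](C)(C)C)[C@@H]1CCCC=C1C | intermediate (not isolated)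
7 | 2-[(1S)-2-methylcyclohex-2-en-1-yl]pent-4-enoic acid (C4 epimers) | C=CCC(C(=O)O)[C@@H]1CCCC=C1C | intermediate
8 | 2-(trimethylsilyl)ethyl 2-[(1S)-2-methylcyclohex-2-en-1-yl]pent-4-enoate (C4 epimers) | C=CCC(C(=O)OCC[Si](C)(C)C)[C@@H]1CCCC=C1C | intermediate
9 | 2-(trimethylsilyl)ethyl 2-[(1S)-2-methyl-4-oxocyclohex-2-en-1-yl]pent-4-enoate (C4 epimers) | C=CCC(C(=O)OCC[Si](C)(C)C)[C@@H]1CCC(=O)C=C1C | intermediate
10 | (3R)-5-methoxy-3-methyl-5-oxopentanoic acid (methyl hydrogen (R)-3-methylglutarate) | COC(=O)C[C@H](C)CC(=O)O | starting material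
11 | methyl (3R)-5-hydroxy-3-methylpentanoate | COC(=O)C[C@H](C)CCO | intermediate
12 | methyl (3R)-5-[(tert-butyldimethylsilyl)oxy]-3-methylpentanoate | COC(=O)C[C@H](C)CCO[Si](C)(C)C(C)(C)C | intermediate
13 | (3R)-5-[(tert-butyldimethylsilyl)oxy]-3-methylpentanal | O=CC[C@H](C)CCO[Si](C)(C)C(C)(C)C | intermediate
14 | bromomagnesium enolate of the vinyl adduct of 9 (C8–O–MgBr, C8=C9; vinyl α and methyl β on C10; C4 epimers) | C=CCC(C(=O)OCC[Si](C)(C)C)[C@@H]1CCC(O[Mg]Br)=C[C@@]1(C)C=C | intermediate (not isolated)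
15 | 2-(trimethylsilyl)ethyl 2-[(1S,2S)-2-ethenyl-3-[(3R)-5-(tert-butyldimethylsilyloxy)-1-hydroxy-3-methylpentyl]-2-methyl-4-oxocyclohexyl]pent-4-enoate (mixture at C4, C9 and C11) | C=CCC(C(=O)OCC[Si](C)(C)C)[C@@H]1CCC(=O)C(C(O)C[C@H](C)CCO[Si](C)(C)C(C)(C)C)[C@@]1(C)C=C | intermediate
16 | C11 methanesulfonate of 15 | C=CCC(C(=O)OCC[Si](C)(C)C)[C@@H]1CCC(=O)C(C(OS(C)(=O)=O)C[C@H](C)CCO[Si](C)(C)C(C)(C)C)[C@@]1(C)C=C | intermediate (not isolated)
17 | 2-(trimethylsilyl)ethyl 2-[(1S,2S)-2-ethenyl-3-[(3S)-5-(tert-butyldimethylsilyloxy)-3-methylpentylidene]-2-methyl-4-oxocyclohexyl]pent-4-enoate (E/Z mixture, C4 epimers) | C=CCC(C(=O)OCC[Si](C)(C)C)[C@@H]1CCC(=O)C(=CC[C@H](C)CCO[Si](C)(C)C(C)(C)C)[C@@]1(C)C=C | intermediate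
18 | 2-(trimethylsilyl)ethyl (4aS,8aS)-5-[(3S)-5-(tert-butyldimethylsilyloxy)-3-methylpentylidene]-4a-methyl-6-oxo-1,2,4a,5,6,7,8,8a-octahydronaphthalene-1-carboxylate (trans-fused; C1=C2 alkene; E/Z mixture, C4 epimers) | O=C1CC[C@@H]2[C@](C)(C=CCC2C(=O)OCC[Si](C)(C)C)C1=CC[C@H](C)CCO[Si](C)(C)C(C)(C)C | intermediate
19 | 2-(trimethylsilyl)ethyl (4aS,5R,8aS)-5-[(3S)-5-(tert-butyldimethylsilyloxy)-3-methylpentyl]-4a-methyl-6-oxodecahydronaphthalene-1-carboxylate (C4 epimers) | O=C1CC[C@@H]2[C@](C)(CCCC2C(=O)OCC[Si](C)(C)C)[C@H]1CC[C@H](C)CCO[Si](C)(C)C(C)(C)C | intermediate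
20 | 2-(trimethylsilyl)ethyl (4aS,5S,8aS)-5-[(3S)-5-(tert-butyldimethylsilyloxy)-3-methylpentyl]-4a-methyl-6-methylidenedecahydronaphthalene-1-carboxylate (C4 epimers) | C=C1CC[C@@H]2[C@](C)(CCCC2C(=O)OCC[Si](C)(C)C)[C@H]1CC[C@H](C)CCO[Si](C)(C)C(C)(C)C | intermediate
21 | lithium enolate of 20 (exocyclic C4=C19 ketene acetal) | C=C1CC[C@@H]2[C@](C)(CCCC2=C(O[Li])OCC[Si](C)(C)C)[C@H]1CC[C@H](C)CCO[Si](C)(C)C(C)(C)C | intermediate (not isolated)
22 | 2-(trimethylsilyl)ethyl (1S,4aR,5S,8aR)-5-[(3S)-5-(tert-butyldimethylsilyloxy)-3-methylpentyl]-1,4a-dimethyl-6-methylidenedecahydronaphthalene-1-carboxylate | C=C1CC[C@@H]2[C@](C)(CCC[C@]2(C)C(=O)OCC[Si](C)(C)C)[C@H]1CC[C@H](C)CCO[Si](C)(C)C(C)(C)C | intermediate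
23 | (1S,4aR,5S,8aR)-5-[(3S)-5-hydroxy-3-methylpentyl]-1,4a-dimethyl-6-methylidenedecahydronaphthalene-1-carboxylic acid (15-hydroxylabd-8(17)-en-19-oic acid) | C=C1CC[C@@H]2[C@](C)(CCC[C@]2(C)C(=O)O)[C@H]1CC[C@H](C)CCO | intermediate
24 | (1S,4aR,5S,8aR)-5-[(3S)-5-acetoxy-3-methylpentyl]-1,4a-dimethyl-6-methylidenedecahydronaphthalene-1-carboxylic acid (15-acetoxylabd-8(17)-en-19-oic acid) | C=C1CC[C@@H]2[C@](C)(CCC[C@]2(C)C(=O)O)[C@H]1CC[C@H](C)CCOC(C)=O | target

Total step count: 16. Longest linear sequence: 13 (steps 1–5 and 9–16).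

Steps most likely to fail

Step 9. Conjugate addition to the hindered β,β-disubstituted enone may be slow, so that γ-deprotonation at C5, 1,2-addition or attack on the ester compete, and the magnesium aldolate may revert by retro-aldol on warming. The fallback separates the two events and sets out from 9: CH2=CHMgBr with CuBr·SMe2 (cat.), Me3SiCl and HMPA in THF at −78 °C gives the silyl enol ether F1, and a Mukaiyama aldol addition of F1 to 13 (BF3·OEt2, CH2Cl2, −78 °C) comes back to the route at 15.

Step 5. Hydrogen abstraction may be unselective, with attack at C3 next to the terminal alkene or trapping of the allyl radical at the tertiary C10. The fallback brings the oxygen in by ionic steps and sets out from 8: mCPBA epoxidises only the trisubstituted C9=C10 alkene to the epoxide F2; PhSeNa (from PhSeSePh and NaBH4 in EtOH) opens it at the secondary C9 to the hydroxy selenide F3; oxidation with H2O2 and selenoxide elimination toward C8 gives the tertiary allylic alcohol F4; oxidative 1,3-transposition with pyridinium chlorochromate, [C5H5NH][CrO3Cl], comes back to the route at 9.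

Step 11. The vinyl group on the quaternary C10, crowded further by the alkylidene on C9, may engage too slowly, so that homodimerisation at the allyl terminus takes over. The fallback closes ring A before the side chain is attached and sets out from 9 by way of the silyl enol ether F1 of the step 9 fallback, which has only hydrogen on C9: the same catalyst cyclises it at C1–C2 to the bicyclic silyl enol ether F5; Mukaiyama aldol addition to 13 (BF3·OEt2, −78 °C) gives the bicyclic aldol F6; mesylation and elimination with DBU through the mesylate F7 comes back to the route at 18.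

Further compounds

F1 | step 9 | 2-(trimethylsilyl)ethyl 2-[(1S,2S)-2-ethenyl-2-methyl-4-(trimethylsilyloxy)cyclohex-3-en-1-yl]pent-4-enoate (C4 epimers) | C=CCC(C(=O)OCC[Si](C)(C)C)[C@@H]1CCC(O[Si](C)(C)C)=C[C@@]1(C)C=C
F2 | step 5 | 9,10-epoxide of 8 (epoxide configuration undefined) | C=CCC(C(=O)OCC[Si](C)(C)C)[C@@H]1CCCC2OC12C
F3 | step 5 | 10-hydroxy-9-(phenylselanyl) derivative of 8 | C=CCC(C(=O)OCC[Si](C)(C)C)[C@@H]1CCCC([Se]c2ccccc2)C1(C)O
F4 | step 5 | 2-(trimethylsilyl)ethyl 2-[(1S)-2-hydroxy-2-methylcyclohex-3-en-1-yl]pent-4-enoate (tertiary allylic alcohol, C10 undefined) | C=CCC(C(=O)OCC[Si](C)(C)C)[C@@H]1CCC=CC1(C)O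
F5 | step 11 | 2-(trimethylsilyl)ethyl (4aS,8aS)-4a-methyl-6-(trimethylsilyloxy)-1,2,4a,7,8,8a-hexahydronaphthalene-1-carboxylate (C4 epimers) | C[Si](C)(C)OC1=C[C@@]2(C)C=CCC(C(=O)OCC[Si](C)(C)C)[C@@H]2CC1
F6 | step 11 | bicyclic aldol, 5-[5-(tert-butyldimethylsilyloxy)-1-hydroxy-3-methylpentyl] analogue of 18 (mixture at C9 and C11) | O=C1CC[C@@H]2[C@](C)(C=CCC2C(=O)OCC[Si](C)(C)C)C1C(O)C[C@H](C)CCO[Si](C)(C)C(C)(C)C
F7 | step 11 | C11 methanesulfonate of F6 | O=C1CC[C@@H]2[C@](C)(C=CCC2C(=O)OCC[Si](C)(C)C)C1C(OS(C)(=O)=O)C[C@H](C)CCO[Si](C)(C)C(C)(C)C
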